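Ring A carries oxygen on the adjacent carbons C1 and C6 and on C4 (para to C1). The chain C2-C1(O)-C6(OAr)-C5 is a 2,3-dioxygenated butadiene, and C3-C4 is an alkyne unit whose acetyl group on C4 stands in for the third oxygen.
Late disconnections: O-Me and O-Si cleavage; C3-Br and C5-Br (ortho-bromination directed by a free C4-OH); C4-O from C4-acetyl (Baeyer-Villiger); arene from a cyclohexa-1,4-diene (dehydrogenation).
Key disconnection: C2-C3 and C4-C5, by Diels-Alder reaction of a 2-aryloxy-3-silyloxybutadiene and but-3-yn-2-one.
The diene comes from the ring B phenol, chloroacetone and formaldehyde (ether formation, methylenation, O-silylation). The ring B phenol comes from 2,6-dibromoanisole (C-H borylation/oxidation, one bromination).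
Order of rings: ring B is bought as an arene and only substituted. Ring A is the one ring that is built (step 6), and it is aromatised in step 7.

Key step: step 6

Remark on the chemistry: ring A is numbered C1 (OH), C2 (H), C3 (Br), C4 (OH), C5 (Br), C6 (O-aryl); ring B is the 2,3,5-tribromo-4-hydroxyphenoxy group. The target has no stereocentre, so no stereocontrol is needed. The one transient stereocentre (Mannich base) is racemic and is destroyed in the same flask.

Step 1
Reactants: 1 2,6-dibromoanisole
Product: 3 3,5-dibromo-4-methoxyphenol, via aryl pinacol boronate 2 (not isolated)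
Conditions: [Ir(OMe)(cod)]2 (1.5 mol %), 4,4'-di-tert-butyl-2,2'-bipyridine (3 mol %), B2pin2 (1.0 equiv), cyclohexane, 80 °C; evaporate; then 30% aq. H2O2, NaOH (1 equiv), THF/H2O, 0 °C to rt
Reagents that add atoms: bis(pinacolato)diboron CC1(C)OB(OC1(C)C)B1OC(C)(C)C(C)(C)O1 (boryl group of 2); hydrogen peroxide OO (phenol oxygen of 3)
Why: Iridium-catalysed aromatic C-H borylation is sterically controlled and spares C-Br bonds, so only the C-H para to the methoxy group (the one site without an ortho substituent) is borylated, and the standard alkaline peroxide oxidation of the aryl boronate (1,2-aryl shift from boron to oxygen) turns it into the phenol.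

Step 2
Reactants: 3 3,5-dibromo-4-methoxyphenol
Product: 4 2,3,5-tribromo-4-methoxyphenol
Conditions: Br2 (1.0 equiv), AcOH, rt
Reagents that add atoms: bromine BrBr
Why: Electrophilic aromatic bromination: the free hydroxyl is the strongest director, its para position is occupied by methoxy and its two ortho positions are equivalent, so one equivalent of bromine should give a single tribromide that is deactivated towards a fourth substitution.

Step 3
Reactants: 4 2,3,5-tribromo-4-methoxyphenol; 5 chloroacetone
Product: 6 1-(2,3,5-tribromo-4-methoxyphenoxy)propan-2-one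
Conditions: K2CO3 (1.5 equiv), acetone, reflux
Reagents that add atoms: none
Why: Williamson ether synthesis: the acidic tribromophenol is fully deprotonated by carbonate and its phenoxide displaces chloride from the highly SN2-reactive α-chloro ketone.

Step 4
Reactants: 6 1-(2,3,5-tribromo-4-methoxyphenoxy)propan-2-one
Product: 8 3-(2,3,5-tribromo-4-methoxyphenoxy)but-3-en-2-one, via Mannich base 7 (not isolated)
Conditions: (CH2O)n (1.2 equiv), iPr2NH·CF3CO2H (1.0 equiv), CF3CO2H (10 mol %), THF, reflux
Reagents that add atoms: formaldehyde (as paraformaldehyde) C=O; diisopropylammonium trifluoroacetate CC(C)[NH2+]C(C)C.[O-]C(=O)C(F)(F)F (its amine part stands in 7 only)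
Why: Mannich reaction followed by E1cB loss of the amine (direct α-methylenation of a ketone): the methylene flanked by the carbonyl and the electron-poor aryloxy group is the more acidic α-position and gives the more substituted enol, so the iminium ion is taken up there, as with other methyl ketones that carry an activated methylene, and the stereocentre of racemic 7 disappears again on elimination.

Step 5
Reactants: 8 3-(2,3,5-tribromo-4-methoxyphenoxy)but-3-en-2-one
Product: 9 2-(2,3,5-tribromo-4-methoxyphenoxy)-3-(tert-butyldimethylsilyloxy)buta-1,3-diene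
Conditions: TBSOTf (1.2 equiv), Et3N (2 equiv), CH2Cl2, 0 °C; cold aq. NaHCO3 work-up, short Et3N-deactivated silica plug, amine removed in vacuo
Reagents that add atoms: tert-butyldimethylsilyl trifluoromethanesulfonate CC(C)(C)[Si](C)(C)OS(=O)(=O)C(F)(F)F
Why: Soft enolisation and O-silylation of an enone with a silyl triflate and a tertiary amine is the standard access to 2-silyloxybutadienes from methyl vinyl ketones, and because the methyl group is the only enolisable position of 8, a single cross-conjugated diene can form.

Step 6
Reactants: 9 2-(2,3,5-tribromo-4-methoxyphenoxy)-3-(tert-butyldimethylsilyloxy)buta-1,3-diene; 10 but-3-yn-2-one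
Product: 11 1-[4-(tert-butyldimethylsilyloxy)-5-(2,3,5-tribromo-4-methoxyphenoxy)cyclohexa-1,4-dien-1-yl]ethanone
Conditions: 10 (3 equiv), BHT (5 mol %), toluene, 100 °C, sealed tube, base-washed glass; volatiles removed, product used crude
Reagents that add atoms: none
Why: The diene reacts through its s-cis conformer with the acetylenic ketone in a thermal, concerted but asynchronous suprafacial [4+2] cycloaddition (normal-electron-demand Diels-Alder reaction) that forms C2-C3 and C4-C5 in one event. The closest known reaction type is the cycloaddition of 2-silyloxy- and 2,3-bis(silyloxy)butadienes with ynones and propiolates, which gives cyclohexa-1,4-dienes that are later dehydrogenated to arenes. Ring A closes as a six-membered carbocycle in the intermolecular [4πs+2πs] mode, and no stereocentre arises because every ring atom of 11 is either sp2 or a CH2 group. The step needs regioselectivity (acetyl on C4, para to C1-O, and not on C3): the silyloxy oxygen is a much better π-donor than the aryloxy oxygen, whose lone pair is shared with a tribrominated ring, so the silyl enol ether half dominates the HOMO and its terminal methylene (future C2) bonds ahead to the electrophilic unsubstituted alkyne carbon (future C3). Neutral, acid-free conditions keep the tetrasubstituted C1=C6 bis-enol-ether bond intact, so C6 stays sp2 and the good leaving group ArO cannot be expelled. An excess of the volatile ynone and a radical inhibitor compensate for the reduced s-cis population of a 2,3-disubstituted diene.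

Step 7
Reactants: 11 1-[4-(tert-butyldimethylsilyloxy)-5-(2,3,5-tribromo-4-methoxyphenoxy)cyclohexa-1,4-dien-1-yl]ethanone
Product: 12 1-[4-(tert-butyldimethylsilyloxy)-3-(2,3,5-tribromo-4-methoxyphenoxy)phenyl]ethanone
Conditions: DDQ (1.1 equiv), toluene, 0 °C to rt; filtration
Reagents that add atoms: none
Why: Dehydrogenation of a cyclohexa-1,4-diene with a high-potential quinone: hydride abstraction from C5-H (the cation is stabilised through C6=C1 by the silyloxy oxygen) and proton loss from C2 give the arene under nearly neutral conditions, because the spent hydroquinone precipitates from toluene, so neither the silyl nor the aryloxy group should be lost.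

Step 8
Reactants: 12 1-[4-(tert-butyldimethylsilyloxy)-3-(2,3,5-tribromo-4-methoxyphenoxy)phenyl]ethanone
Product: 13 4-(tert-butyldimethylsilyloxy)-3-(2,3,5-tribromo-4-methoxyphenoxy)phenyl acetate
Conditions: mCPBA (2.5 equiv), CH2Cl2, 40 °C, dark
Reagents that add atoms: 3-chloroperbenzoic acid OOC(=O)c1cccc(Cl)c1
Why: Baeyer-Villiger oxidation: in the peracid adduct the aryl group, made electron-rich by the para silyloxy oxygen, migrates in preference to methyl and places oxygen on C4 exactly where the acetyl group stood, while aryl silyl ether, diaryl ether and C-Br bonds are inert to the peracid.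

Step 9
Reactants: 13 4-(tert-butyldimethylsilyloxy)-3-(2,3,5-tribromo-4-methoxyphenoxy)phenyl acetate
Product: 14 4-(tert-butyldimethylsilyloxy)-3-(2,3,5-tribromo-4-methoxyphenoxy)phenol
Conditions: pyrrolidine (2 equiv), CH2Cl2, 0 °C
Reagents that add atoms: none
Why: Aminolysis of an aryl ester (an activated ester) by a secondary amine is fast at 0 °C, whereas the aryl silyl ether, which hydroxide or methoxide could attack, is not touched by the amine.

Step 10
Reactants: 14 4-(tert-butyldimethylsilyloxy)-3-(2,3,5-tribromo-4-methoxyphenoxy)phenol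
Product: 16 2,6-dibromo-4-(tert-butyldimethylsilyloxy)-3-(2,3,5-tribromo-4-methoxyphenoxy)phenol, via C3-monobromide 15 (not isolated)
Conditions: NBS (2.05 equiv), iPr2NH (10 mol %), CH2Cl2, -20 °C to rt, dark
Reagents that add atoms: N-bromosuccinimide O=C1CCC(=O)N1Br
Why: Amine-catalysed ortho-bromination of a phenol with NBS (electrophilic aromatic substitution without free HBr): the free C4-OH is the strongest donor and its para position C1 is blocked, so bromine enters at C3 (also para to the ether oxygen) and then at C5, while C2 lies only ortho to the bulky, weaker silyloxy donor and ring B is deactivated by three bromines.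

Step 11
Reactants: 16 2,6-dibromo-4-(tert-butyldimethylsilyloxy)-3-(2,3,5-tribromo-4-methoxyphenoxy)phenol
Product: 17 3,5-dibromo-2-(2,3,5-tribromo-4-methoxyphenoxy)benzene-1,4-diol
Conditions: TBAF (1.1 equiv), AcOH (1.5 equiv), THF, 0 °C, argon
Reagents that add atoms: none
Why: Fluoride-induced cleavage of the aryl silyl ether, driven by the Si-F bond, is run as a separate step because BBr3 cannot be relied on to remove a hindered aryl silyl ether, and the acetic acid buffer keeps the hydroquinone protonated and safe from air oxidation.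

Step 12
Reactants: 17 3,5-dibromo-2-(2,3,5-tribromo-4-methoxyphenoxy)benzene-1,4-diol
Product: 18 3,5-dibromo-2-(2,3,5-tribromo-4-hydroxyphenoxy)benzene-1,4-diol (CNP0084224.0)
Conditions: BBr3 (5 equiv), CH2Cl2, -78 °C to rt; then ice/H2O
Reagents that add atoms: none
Why: Lewis-acid cleavage of an aryl methyl ether: BBr3 binds the methoxy oxygen, which the two ortho bromines twist out of conjugation, bromide attacks the methyl group by SN2, the diaryl ether and the C-Br bonds are not affected, and hydrolysis of the aryl borates releases the triol.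

Compound list
1 | 2,6-dibromoanisole | COc1c(Br)cccc1Br | starting material
2 | 2-(3,5-dibromo-4-methoxyphenyl)-4,4,5,5-tetramethyl-1,3,2-dioxaborolane | COc1c(Br)cc(cc1Br)B1OC(C)(C)C(C)(C)O1 | intermediate (not isolated)
3 | 3,5-dibromo-4-methoxyphenol | COc1c(Br)cc(O)cc1Br | intermediate
4 | 2,3,5-tribromo-4-methoxyphenol | COc1c(Br)cc(O)c(Br)c1Br | intermediate
5 | chloroacetone | CC(=O)CCl | starting material
6 | 1-(2,3,5-tribromo-4-methoxyphenoxy)propan-2-one | CC(=O)COc1cc(Br)c(OC)c(Br)c1Br | intermediate
7 | 4-(diisopropylamino)-3-(2,3,5-tribromo-4-methoxyphenoxy)butan-2-one (racemic) | CC(=O)C(CN(C(C)C)C(C)C)Oc1cc(Br)c(OC)c(Br)c1Br | intermediate (not isolated)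
8 | 3-(2,3,5-tribromo-4-methoxyphenoxy)but-3-en-2-one | CC(=O)C(=C)Oc1cc(Br)c(OC)c(Br)c1Br | intermediate
9 | 2-(2,3,5-tribromo-4-methoxyphenoxy)-3-(tert-butyldimethylsilyloxy)buta-1,3-diene | C=C(O[Si](C)(C)C(C)(C)C)C(=C)Oc1cc(Br)c(OC)c(Br)c1Br | intermediate
10 | but-3-yn-2-one | CC(=O)C#C | starting material
11 | 1-[4-(tert-butyldimethylsilyloxy)-5-(2,3,5-tribromo-4-methoxyphenoxy)cyclohexa-1,4-dien-1-yl]ethanone | CC(=O)C1=CCC(O[Si](C)(C)C(C)(C)C)=C(Oc2cc(Br)c(OC)c(Br)c2Br)C1 | intermediate
12 | 1-[4-(tert-butyldimethylsilyloxy)-3-(2,3,5-tribromo-4-methoxyphenoxy)phenyl]ethanone | CC(=O)c1ccc(O[Si](C)(C)C(C)(C)C)c(Oc2cc(Br)c(OC)c(Br)c2Br)c1 | intermediate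
13 | 4-(tert-butyldimethylsilyloxy)-3-(2,3,5-tribromo-4-methoxyphenoxy)phenyl acetate | CC(=O)Oc1ccc(O[Si](C)(C)C(C)(C)C)c(Oc2cc(Br)c(OC)c(Br)c2Br)c1 | intermediate
14 | 4-(tert-butyldimethylsilyloxy)-3-(2,3,5-tribromo-4-methoxyphenoxy)phenol | Oc1ccc(O[Si](C)(C)C(C)(C)C)c(Oc2cc(Br)c(OC)c(Br)c2Br)c1 | intermediate
15 | 2-bromo-4-(tert-butyldimethylsilyloxy)-5-(2,3,5-tribromo-4-methoxyphenoxy)phenol | Oc1cc(Oc2cc(Br)c(OC)c(Br)c2Br)c(O[Si](C)(C)C(C)(C)C)cc1Br | intermediate (not isolated)
16 | 2,6-dibromo-4-(tert-butyldimethylsilyloxy)-3-(2,3,5-tribromo-4-methoxyphenoxy)phenol | Oc1c(Br)cc(O[Si](C)(C)C(C)(C)C)c(Oc2cc(Br)c(OC)c(Br)c2Br)c1Br | intermediate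
17 | 3,5-dibromo-2-(2,3,5-tribromo-4-methoxyphenoxy)benzene-1,4-diol | Oc1cc(Br)c(O)c(Br)c1Oc1cc(Br)c(OC)c(Br)c1Br | intermediate
18 | 3,5-dibromo-2-(2,3,5-tribromo-4-hydroxyphenoxy)benzene-1,4-diol | Oc1cc(Br)c(O)c(Br)c1Oc1cc(Br)c(O)c(Br)c1Br | target

Total step count: 12. Longest linear sequence: 12 steps (1 to 18).

Steps most likely to fail

1. Step 6. The two large oxygen substituents may twist the diene out of the planar s-cis form and slow the cycloaddition. During a long heating period the regiocontrol may erode, the silyl enol ether may hydrolyse, or the ynone may polymerise. The fallback gives up the construction of ring A and joins two finished arenes. It sets out from phenol 4, which is coupled with commercial (5-acetyl-2-methoxyphenyl)boronic acid in a Chan-Lam coupling (Cu(OAc)2, pyridine, 4 Å molecular sieves, CH2Cl2, air, rt); this oxidative copper coupling leaves C-Br bonds alone. The product is 1-[4-methoxy-3-(2,3,5-tribromo-4-methoxyphenoxy)phenyl]ethanone F1. Baeyer-Villiger oxidation (mCPBA, CH2Cl2) gives 4-methoxy-3-(2,3,5-tribromo-4-methoxyphenoxy)phenyl acetate F2. Aminolysis with pyrrolidine gives 4-methoxy-3-(2,3,5-tribromo-4-methoxyphenoxy)phenol F3. NBS (2 equiv, catalytic iPr2NH) gives 2,6-dibromo-4-methoxy-3-(2,3,5-tribromo-4-methoxyphenoxy)phenol F4. BBr3 then cleaves both methyl ethers, so the fallback comes back to the route at target 18.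

2. Step 4. Aminomethylation may take place on the methyl side or at both α-positions, and the electron-poor enone may oligomerise during the reflux. The fallback fixes the site of methylenation with a phosphonate as activating group. It sets out from phenol 4. Rh2(OAc)4-catalysed O-H insertion of the carbenoid from dimethyl (1-diazo-2-oxopropyl)phosphonate (toluene, 80 °C) gives racemic dimethyl [1-(2,3,5-tribromo-4-methoxyphenoxy)-2-oxopropyl]phosphonate F5. A Horner-Wadsworth-Emmons olefination with aqueous formaldehyde (K2CO3, THF/H2O, 0 °C to rt) can place the methylene group only on the phosphorus-bearing carbon, and it comes back to the route at enone 8.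

3. Step 10. Electrophilic bromine may attack C1 in the ipso sense and oxidise the mono-silylated hydroquinone to the quinone with loss of the silyl group. The reaction may also stall after the first bromination, because C5 lies between two oxygen substituents, or the second bromination may leak to C2. The fallback replaces the silyl group by an electron-withdrawing ester that cannot leave in this way and that deactivates C2. It sets out from acetate 13. Buffered fluoride (TBAF, AcOH, THF, 0 °C) gives 4-hydroxy-3-(2,3,5-tribromo-4-methoxyphenoxy)phenyl acetate F6. Pivaloyl chloride (Et3N, DMAP, CH2Cl2) gives 4-acetoxy-2-(2,3,5-tribromo-4-methoxyphenoxy)phenyl pivalate F7. Pyrrolidine at 0 °C removes only the unhindered acetate and gives 4-hydroxy-2-(2,3,5-tribromo-4-methoxyphenoxy)phenyl pivalate F8. Br2 (2 equiv, NaOAc, AcOH) gives 3,5-dibromo-4-hydroxy-2-(2,3,5-tribromo-4-methoxyphenoxy)phenyl pivalate F9. Methanolysis (K2CO3, MeOH, argon, rt) comes back to the route at hydroquinone 17.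

Further compounds
F1 | step 6 | 1-[4-methoxy-3-(2,3,5-tribromo-4-methoxyphenoxy)phenyl]ethanone | CC(=O)c1ccc(OC)c(Oc2cc(Br)c(OC)c(Br)c2Br)c1
F2 | step 6 | 4-methoxy-3-(2,3,5-tribromo-4-methoxyphenoxy)phenyl acetate | CC(=O)Oc1ccc(OC)c(Oc2cc(Br)c(OC)c(Br)c2Br)c1
F3 | step 6 | 4-methoxy-3-(2,3,5-tribromo-4-methoxyphenoxy)phenol | Oc1ccc(OC)c(Oc2cc(Br)c(OC)c(Br)c2Br)c1
F4 | step 6 | 2,6-dibromo-4-methoxy-3-(2,3,5-tribromo-4-methoxyphenoxy)phenol | Oc1c(Br)cc(OC)c(Oc2cc(Br)c(OC)c(Br)c2Br)c1Br
F5 | step 4 | dimethyl [1-(2,3,5-tribromo-4-methoxyphenoxy)-2-oxopropyl]phosphonate (racemic) | COP(=O)(OC)C(Oc1cc(Br)c(OC)c(Br)c1Br)C(C)=O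
F6 | step 10 | 4-hydroxy-3-(2,3,5-tribromo-4-methoxyphenoxy)phenyl acetate | CC(=O)Oc1ccc(O)c(Oc2cc(Br)c(OC)c(Br)c2Br)c1
F7 | step 10 | 4-acetoxy-2-(2,3,5-tribromo-4-methoxyphenoxy)phenyl pivalate | CC(=O)Oc1ccc(OC(=O)C(C)(C)C)c(Oc2cc(Br)c(OC)c(Br)c2Br)c1
F8 | step 10 | 4-hydroxy-2-(2,3,5-tribromo-4-methoxyphenoxy)phenyl pivalate | Oc1ccc(OC(=O)C(C)(C)C)c(Oc2cc(Br)c(OC)c(Br)c2Br)c1
F9 | step 10 | 3,5-dibromo-4-hydroxy-2-(2,3,5-tribromo-4-methoxyphenoxy)phenyl pivalate | Oc1c(Br)cc(OC(=O)C(C)(C)C)c(Oc2cc(Br)c(OC)c(Br)c2Br)c1Br
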